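**Strategy.** The para-quinone ring is cut at the two bonds that join its carbonyl carbons to the hydroxy-bearing and the pentadecyl-bearing ring carbons. This C(OH)=C(C15H31) unit is an alkyne in disguise (1-ethoxyheptadec-1-yne), and the remaining O=C–C(CH3)=C(OH)–C=O chain is the ring-opened form of 3-methoxy-4-methylcyclobutenedione. In the key step a five-membered maleoylcobalt metallacycle, obtained by insertion of monovalent cobalt into the dione C–C bond, takes up the ynol ether in a formal [4+2] annulation and forms both acyl–alkyne bonds at once. The acyl–C(OEt) bond unites two electrophilic, carboxyl-type carbons through the polarity-reversed acyl–cobalt bond. Hydrolysis of both enol ethers then gives the target.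

Key step: step 4

Remark: the target has no stereocentre and is made as the 2,5-dihydroxy-1,4-benzoquinone tautomer drawn; cobalt complex 9 is assumed to be the neutral six-coordinate CoCl(dimethylglyoxime)(pyridine)(acyl)2 species, and dative bonds in the SMILES of cobalt complexes are written charge-separated.

**Step 1**
Reactants: 1 dimethyl squarate (3,4-dimethoxycyclobut-3-ene-1,2-dione)
Product: 3 3-methoxy-4-methylcyclobut-3-ene-1,2-dione, via hydroxycyclobutenone adduct 2 (not isolated)
Conditions: MeLi (1.05 equiv), THF, −78 °C; then 12 M HCl, CH2Cl2, 0 °C → rt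
Reagents that add atoms: methyllithium [Li]C
Why: 1,2-addition of methyllithium to one squarate carbonyl, then acid-promoted allylic transposition of the tertiary hydroxyl with loss of methanol (the usual squarate-to-cyclobutenedione sequence), should give the 3-alkoxy-4-alkyl dione; the stereocentre of racemic 2 is destroyed.

**Step 2**
Reactants: 4 ethoxyacetylene; 5 1-bromopentadecane
Product: 7 1-ethoxyheptadec-1-yne, via lithium ethoxyacetylide 6 (not isolated)
Conditions: n-BuLi (1.0 equiv), THF, −78 °C; then 5, HMPA, Bu4NI (cat.), −78 °C → rt; filtration through basic Al2O3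
Reagents that add atoms: none
Why: Deprotonation of the terminal ynol ether and SN2 alkylation of the lithium acetylide with the primary bromide (acetylide alkylation, with HMPA and iodide catalysis) should give the internal ynol ether.

**Step 3**
Reactants: 3 3-methoxy-4-methylcyclobut-3-ene-1,2-dione
Product: 9 chloro(dimethylglyoxime)(pyridine)cobalt 2-methoxy-3-methylmaleoyl metallacycle (trivalent cobalt), via bis(triphenylphosphine) maleoylcobalt chloride 8 (not isolated)
Conditions: ClCo(PPh3)3 (1.0 equiv), benzene, rt, N2; then dimethylglyoxime (1.1 equiv), pyridine, rt; crystallisation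
Reagents that add atoms: chlorotris(triphenylphosphine)cobalt Cl[Co-3]([P+](c1ccccc1)(c1ccccc1)c1ccccc1)([P+](c1ccccc1)(c1ccccc1)c1ccccc1)[P+](c1ccccc1)(c1ccccc1)c1ccccc1; dimethylglyoxime CC(=NO)C(C)=NO; pyridine c1ccncc1
Why: Oxidative addition of monovalent cobalt into the strained C(=O)–C(=O) bond (C–C bond activation) should give the five-membered trivalent maleoylcobalt metallacycle, and exchange of both phosphines for the dimethylglyoxime chelate plus pyridine should give an air-stable complex free of phosphine that responds to Lewis acids.

**Step 4**
Reactants: 9 chloro(dimethylglyoxime)(pyridine)cobalt 2-methoxy-3-methylmaleoyl metallacycle; 7 1-ethoxyheptadec-1-yne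
Product: 10 2-ethoxy-5-methoxy-6-methyl-3-pentadecyl-1,4-benzoquinone
Conditions: 7 (1.5 equiv), SnCl4 (0.2 equiv), CH2Cl2, 4 Å MS, 0 °C → rt, N2
Reagents that add atoms: none
Why: The Lewis acid binds the more basic vinylogous-ester acyl oxygen (the acyl next to C–CH3) and labilises chloride, the ynol ether coordinates to trivalent cobalt, the other, more electrophilic acyl group (next to C–OCH3) migrates onto the nucleophilic pentadecyl-bearing alkyne carbon to give a seven-membered cobaltacycle, and C–C reductive elimination joins the ethoxy-bearing carbon to the remaining acyl carbon with release of monovalent cobalt. The closest known reaction type is the quinone synthesis from maleoylcobalt or phthaloylcobalt complexes and alkynes (alkyne insertion into a metallacycle followed by reductive elimination). The six-membered quinone ring is closed as a formal [4+2] annulation, the ring-closing event being reductive elimination from the seven-membered metallacycle. No stereocentre is formed. The step needs regiocontrol (2,5- against 2,6-dialkoxy pattern), which matched polarisation should secure: the electron-rich β-carbon of the ynol ether pairs with the acyl carbon that the methoxy group does not deactivate, so the ethoxy carbon ends on the acyl carbon next to C–CH3. Survival of the acid-sensitive ynol ether is addressed by substoichiometric SnCl4, low temperature and an anhydrous medium.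

**Step 5**
Reactants: 10 2-ethoxy-5-methoxy-6-methyl-3-pentadecyl-1,4-benzoquinone
Product: 11 2,5-dihydroxy-3-methyl-6-pentadecyl-1,4-benzoquinone
Conditions: 2 M NaOH (aq), EtOH, 70 °C, N2; then 2 M HCl, 0 °C
Reagents that add atoms: sodium hydroxide [Na+].[OH-]
Why: Both alkoxy groups are vinylogous ester groups of the quinone, so hydroxide should displace methoxide and ethoxide by conjugate addition–elimination (vinylogous saponification), and the resulting dianion should resist further attack until acidification liberates the dihydroxyquinone.

**Compound list**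
1 | dimethyl squarate (3,4-dimethoxycyclobut-3-ene-1,2-dione) | COC1=C(OC)C(=O)C1=O | starting material
2 | 4-hydroxy-2,3-dimethoxy-4-methylcyclobut-2-en-1-one (racemic) | COC1=C(OC)C(C)(O)C1=O | intermediate
3 | 3-methoxy-4-methylcyclobut-3-ene-1,2-dione | COC1=C(C)C(=O)C1=O | intermediate
4 | ethoxyacetylene (ethoxyethyne) | CCOC#C | starting material
5 | 1-bromopentadecane | CCCCCCCCCCCCCCCBr | starting material
6 | lithium ethoxyacetylide | [Li]C#COCC | intermediate
7 | 1-ethoxyheptadec-1-yne | CCCCCCCCCCCCCCCC#COCC | intermediate
8 | chlorobis(triphenylphosphine)cobalt 2-methoxy-3-methylmaleoyl metallacycle (trivalent cobalt) | COC1=C(C)C(=O)[Co-2](Cl)([P+](c2ccccc2)(c2ccccc2)c2ccccc2)([P+](c2ccccc2)(c2ccccc2)c2ccccc2)C1=O | intermediate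
9 | chloro(dimethylglyoxime)(pyridine)cobalt 2-methoxy-3-methylmaleoyl metallacycle (trivalent cobalt) | COC1=C(C)C(=O)[Co-3]2(Cl)([n+]3ccccc3)([N+](O)=C(C)C(C)=[N+]2O)C1=O | intermediate
10 | 2-ethoxy-5-methoxy-6-methyl-3-pentadecyl-1,4-benzoquinone | CCCCCCCCCCCCCCCC1=C(OCC)C(=O)C(C)=C(OC)C1=O | intermediate
11 | 2,5-dihydroxy-3-methyl-6-pentadecyl-1,4-benzoquinone | CCCCCCCCCCCCCCCC1=C(O)C(=O)C(C)=C(O)C1=O | target

**Total step count:** 5
**Longest linear sequence:** 4 steps (steps 1, 3, 4, 5); step 2 is a one-step branch.

**Steps most likely to fail**

Step 4. The alkyne may insert with the opposite orientation, giving the 2,6-dialkoxy pattern, or the ynol ether may be consumed by Lewis-acid-induced oligomerisation or hydration before it inserts. The fallback builds the substituents on a preformed arene and sets out from 5 and commercial 1,2,4,5-tetramethoxybenzene. Ortho-lithiation (n-BuLi, TMEDA, THF, 0 °C) and quenching with MeI should give 1,2,4,5-tetramethoxy-3-methylbenzene F1. A second lithiation at the remaining ring position and alkylation with 5 (THF/HMPA) should give 1,2,4,5-tetramethoxy-3-methyl-6-pentadecylbenzene F2. Oxidative demethylation with (NH4)2Ce(NO3)6 in MeCN/H2O at 0 °C should give 2,5-dimethoxy-3-methyl-6-pentadecyl-1,4-benzoquinone F3. Hydrolysis of F3 under the conditions of step 5 brings the fallback back to the route at 11.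

Step 3. Insertion of cobalt into the electron-rich dione may stay incomplete, or the metallacycle may be lost during the exchange of phosphine for dimethylglyoxime, and ClCo(PPh3)3 is sensitive to oxygen. The fallback is a metal-free thermal ring expansion that sets out from 3 and 6, with 6 made from 4 as in step 2. Addition of 6 to the more electrophilic carbonyl of 3 (the one next to C–OCH3; THF, −78 °C, aq. NH4Cl quench) should give racemic 4-(ethoxyethynyl)-4-hydroxy-3-methoxy-2-methylcyclobut-2-en-1-one F4. Thermolysis in p-xylene at 140 °C (Moore rearrangement: electrocyclic opening to a vinylketene, closure onto the alkyne, hydrogen transfer) should give 2-ethoxy-5-methoxy-6-methyl-1,4-benzoquinone F5. Silver-catalysed decarboxylative radical alkylation of its single free ring position with hexadecanoic acid (AgNO3 cat., (NH4)2S2O8, MeCN/H2O, 70 °C) should give 10, where the fallback returns to the route.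

Step 5. Cleavage of the second enol ether may stay incomplete, or the electron-rich dianion may degrade by oxidation or ring contraction in hot alkali. The fallback cleaves the ethers at the arene oxidation level and sets out from 10. Reduction with Na2S2O4 (EtOAc/H2O) should give 2-ethoxy-5-methoxy-6-methyl-3-pentadecylbenzene-1,4-diol F6. BBr3 (CH2Cl2, −78 °C → rt) should cleave both alkyl aryl ethers to give 3-methyl-6-pentadecylbenzene-1,2,4,5-tetrol F7. Oxidation by air during aqueous work-up should return the route at 11.

**Further compounds**
F1 | step 4 | 1,2,4,5-tetramethoxy-3-methylbenzene | COc1cc(OC)c(OC)c(C)c1OC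
F2 | step 4 | 1,2,4,5-tetramethoxy-3-methyl-6-pentadecylbenzene | CCCCCCCCCCCCCCCc1c(OC)c(OC)c(C)c(OC)c1OC
F3 | step 4 | 2,5-dimethoxy-3-methyl-6-pentadecyl-1,4-benzoquinone | CCCCCCCCCCCCCCCC1=C(OC)C(=O)C(C)=C(OC)C1=O
F4 | step 3 | 4-(ethoxyethynyl)-4-hydroxy-3-methoxy-2-methylcyclobut-2-en-1-one (racemic) | CCOC#CC1(O)C(OC)=C(C)C1=O
F5 | step 3 | 2-ethoxy-5-methoxy-6-methyl-1,4-benzoquinone | CCOC1=CC(=O)C(OC)=C(C)C1=O
F6 | step 5 | 2-ethoxy-5-methoxy-6-methyl-3-pentadecylbenzene-1,4-diol | CCCCCCCCCCCCCCCc1c(OCC)c(O)c(C)c(OC)c1O
F7 | step 5 | 3-methyl-6-pentadecylbenzene-1,2,4,5-tetrol | CCCCCCCCCCCCCCCc1c(O)c(O)c(C)c(O)c1O
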